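## Retrosynthetic overview
1. The two malonate acyl C–O bonds are cut last: target ⇒ dimethyl malonate + two labda-7,13-dien-15-ol units. The same step shuttles the allylic C–O bond between C15 and C13, so that only the 13E alcohol is esterified.
2. Δ7 alkene ⇒ E1 loss of acetic acid from an 8α-acetate. The side chain is held as an acid-tolerant primary allylic acetate during this step.
3. C15–O bond ⇒ 1,3-acyloxy shift of the tertiary allylic 13-acetate (C13–O to C15–O).
4. Diacetate ⇒ (−)-sclareol + acetyl chloride.
5. No ring is formed. Ring A and ring B (the trans-decalin with C5, C9 and C10) come intact from sclareol.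

Assumption: labdane numbering is used. The SMILES decodes as two identical normal-series halves (5S,9S,10S; 5α-H, 9α-H, 10β-CH3), the same series as (−)-sclareol, with both C13=C14 bonds E.

## Route

Step 1
Reactants: 1 (−)-sclareol, (13R)-labd-14-ene-8α,13-diol (5S,8R,9R,10S,13R); 2 acetyl chloride
Product: 3 sclareol diacetate, (13R)-8α,13-diacetoxylabd-14-ene
Conditions: AcCl (5 equiv), PhNMe2 (6 equiv), CH2Cl2, 0 °C to rt, 36 h
Reagents that add atoms: acetyl chloride (2), CC(=O)Cl
Why: O-acylation with an acyl chloride and the weak base PhNMe2 esterifies both hindered tertiary alcohols without ionising the allylic C13–O bond, so no manoyl oxide or diene forms, and C8 and C13 keep their configuration because only O–H bonds are broken.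

Step 2
Reactants: 3 sclareol diacetate
Product: 4 8α,15-diacetoxylabd-13-ene (13E/13Z about 4:1)
Conditions: PdCl2(MeCN)2 (5 mol %), THF, rt, 12 h
Reagents that add atoms: none
Why: This is a cyclisation-induced [3,3] rearrangement of an allylic ester (1,3-acyloxy transposition under divalent palladium) in which the metal binds the vinyl group and the 13-acetate carbonyl oxygen attacks C15 to give a 1,3-dioxan-2-ylium palladium alkyl that opens to the more stable primary acetate with a trisubstituted alkene; no free allyl cation is involved, so the 8α-acetate and the ring stereocentres survive, and the alkene geometry is only partly controlled (CH3 against CH2 on C13) and is settled in step 4.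

Step 3
Reactants: 4 8α,15-diacetoxylabd-13-ene
Product: 6 labda-7,13-dien-15-ol (13E/13Z about 4:1), via labda-7,13-dien-15-yl acetate 5 (not isolated)
Conditions: p-TsOH·H2O (5 mol %), toluene, 70 °C, 1–2 h (GC control); concentrate (AcOH leaves with toluene); K2CO3 (0.3 equiv), MeOH, rt, 3 h; AgNO3–SiO2 chromatography (the E and Z fractions of the Δ7 series are pooled)
Reagents that add atoms: none
Why: E1 elimination after acid-catalysed alkyl–oxygen (AAL1) ionisation of the tertiary 8-acetate is sped by relief of the 1,3-diaxial C17/C20 methyl clash, the cation loses the axial 7α-H, any exocyclic alkene is re-protonated and funnelled to the trisubstituted Δ7 alkene while the shielded 9α-H reacts slowly, there is no free 8-OH that could close an 8,13-ether, the primary allylic acetate ionises far more slowly in toluene, and the base-catalysed methanolysis that follows frees the 15-OH without touching C5, C9 or C10.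

Step 4
Reactants: 6 labda-7,13-dien-15-ol (13E/13Z mixture, 2.15 equiv); 7 dimethyl malonate (1 equiv)
Product: 10 bis[(13E)-labda-7,13-dien-15-yl] malonate, via labda-7,14-dien-13-ol 8 (not isolated), via methyl labdadienyl malonate 9 (not isolated)
Conditions: VO(OSiPh3)3 (10 mol %), Candida antarctica lipase B immobilised on acrylic resin, toluene, 60 °C, 250 mbar with slow Ar bleed (MeOH stripped), 24–48 h; filter; SiO2 chromatography
Reagents that add atoms: dimethyl malonate (7), COC(=O)CC(=O)OC
Why: Proposed new method: a geometry-correcting vanadate/lipase relay in which VO(OSiPh3)3 (pentavalent vanadium) exchanges a siloxide for the free allylic alcohol and moves the C–O bond between C15 and C13 by a chair-like [3,3] 1,3-oxygen shift of the vanadate ester, so that 13Z-6, tertiary 8 and 13E-6 interconvert while esters stay untouched, and the lipase, which never acylates the tertiary alcohol 8 and should take the extended 13E alcohol much faster than the 13Z isomer (whose decalin-bearing chain folds back over the CH2OH group in the narrow alcohol channel), drains only 13E-6 from this pool (Curtin–Hammett) through the malonyl-enzyme first to 9 and then to 10, with methanol removal making each exit practically irreversible, so that both ester C–O bonds are formed and both E alkenes are set in one operation without touching C5, C9, C10 or the Δ7 alkenes; the closest known reaction type is the lipase/oxovanadium dynamic kinetic resolution of secondary allylic alcohols with 1,3-transposition, which has not been used to select alkene geometry, to deliver primary allylic esters or with a two-fold acyl donor.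

## Compound list
1 | (−)-sclareol, (13R)-labd-14-ene-8α,13-diol | C[C@@]1(O)CC[C@H]2C(C)(C)CCC[C@]2(C)[C@H]1CC[C@@](C)(O)C=C | starting material
2 | acetyl chloride | CC(=O)Cl | starting material
3 | sclareol diacetate, (13R)-8α,13-diacetoxylabd-14-ene | C[C@@]1(OC(C)=O)CC[C@H]2C(C)(C)CCC[C@]2(C)[C@H]1CC[C@@](C)(OC(C)=O)C=C | intermediate
4 | 8α,15-diacetoxylabd-13-ene, 13E/13Z about 4:1 (alkene geometry left open on purpose) | C[C@@]1(OC(C)=O)CC[C@H]2C(C)(C)CCC[C@]2(C)[C@H]1CCC(C)=CCOC(C)=O | intermediate
5 | labda-7,13-dien-15-yl acetate, 13E/13Z mixture, not isolated | CC1=CC[C@H]2C(C)(C)CCC[C@]2(C)[C@H]1CCC(C)=CCOC(C)=O | intermediate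
6 | labda-7,13-dien-15-ol, 13E/13Z about 4:1 (5S,9S,10S) | CC1=CC[C@H]2C(C)(C)CCC[C@]2(C)[C@H]1CCC(C)=CCO | intermediate
7 | dimethyl malonate | COC(=O)CC(=O)OC | starting material
8 | labda-7,14-dien-13-ol, both C13 epimers, relay alcohol, not isolated | CC1=CC[C@H]2C(C)(C)CCC[C@]2(C)[C@H]1CCC(C)(O)C=C | intermediate
9 | methyl (13E)-labda-7,13-dien-15-yl malonate, not isolated | CC1=CC[C@H]2C(C)(C)CCC[C@]2(C)[C@H]1CC/C(C)=C/COC(=O)CC(=O)OC | intermediate
10 | bis[(13E)-labda-7,13-dien-15-yl] malonate (CNP0113044.1) | CC1=CC[C@H]2C(C)(C)CCC[C@]2(C)[C@H]1CC/C(C)=C/COC(=O)CC(=O)OC/C=C(\C)CC[C@H]1C(C)=CC[C@H]2C(C)(C)CCC[C@]12C | target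

## Step count and risks
Total step count: 4. Longest linear sequence: 4 (1 → 3 → 4 → 6 → 10).

C5, C9 and C10 come from sclareol and are never at risk of epimerisation. The C9 descriptor changes from R to S only because the CIP priorities change when the 8-oxygen is lost.

**Step 4 (the new step).**
- The vanadate shuttle may be too slow at a temperature the enzyme tolerates.
- The lipase may not discriminate E from Z well enough.
- The tertiary alcohol 8 may dehydrate.

The fallback uses known chemistry, sets out from 6 and comes back at 10. Compound 6 is separated on AgNO3-impregnated silica to give pure (13E)-labda-7,13-dien-15-ol F4. This is coupled by Steglich esterification with malonic acid (0.5 equiv), DCC and catalytic DMAP in CH2Cl2, 0 °C to rt. The Z alcohol is discarded.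

**Step 3.** The cationic elimination may give too much Δ8(9) or Δ8(17) alkene, or may ionise the allylic acetate.

The fallback sets out from 4 and comes back at 5, which is then methanolysed as in step 3.
- It replaces the cation by a thermal syn-elimination followed by a radical isomerisation.
- Refluxing 2,4,6-collidine expels the 8-acetate to give mainly labda-8(17),13-dien-15-yl acetate F3, together with some 5.
- Cobalt-hydride hydrogen-atom-transfer isomerisation then moves only the 1,1-disubstituted alkene. The conditions are chloro[N,N′-bis(3,5-di-tert-butylsalicylidene)-1,2-cyclohexanediaminato]cobalt (trivalent cobalt, 3 mol %) and PhSiH3 (10 mol %) in benzene at rt.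
- The C8 radical gives up the accessible C7–H, which leads to the Δ7 alkene.

**Step 2.** The shift may stall at equilibrium or the catalyst may decompose to palladium black.

The fallback sets out from 3 and comes back at 4, and it goes through an allylic halide instead of a sigmatropic shift.
- NaOMe (0.2 equiv) in MeOH at rt removes the less shielded side-chain acetate to give sclareol 8-monoacetate F1.
- PBr3 with pyridine in Et2O at −10 °C gives, by SN2′ displacement, 8α-acetoxy-15-bromolabd-13-ene F2.
- KOAc in DMF at rt then gives 4.

## Further compounds
F1 | step 2 | sclareol 8-monoacetate, (13R)-8α-acetoxylabd-14-en-13-ol | C[C@@]1(OC(C)=O)CC[C@H]2C(C)(C)CCC[C@]2(C)[C@H]1CC[C@@](C)(O)C=C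
F2 | step 2 | 8α-acetoxy-15-bromolabd-13-ene, 13E/13Z mixture | C[C@@]1(OC(C)=O)CC[C@H]2C(C)(C)CCC[C@]2(C)[C@H]1CCC(C)=CCBr
F3 | step 3 | labda-8(17),13-dien-15-yl acetate, 13E/13Z mixture | C=C1CC[C@H]2C(C)(C)CCC[C@]2(C)[C@H]1CCC(C)=CCOC(C)=O
F4 | step 4 | (13E)-labda-7,13-dien-15-ol | CC1=CC[C@H]2C(C)(C)CCC[C@]2(C)[C@H]1CC/C(C)=C/CO
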